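Birch, alder and elm are neighbours: the same charge and the same self-destroying catalyst in different vessels.

    substrate ⇌ other conformer (K1 = 0.472, k1 = 3.05 × 10⁻⁵ /s)
    2 free catalyst → spent catalyst (k2 = 0.00736 /M/s)
    substrate + free catalyst → free catalyst + target (k3 = 0.0235 /M/s)
    free catalyst + other conformer → free catalyst + isomer of the product (k4 = 0.0338 /M/s)

| flask | substrate | free catalyst | time | remark |
|---|---|---|---|---|
| birch | 0.80 M (fed, over 20.0 h) | 0.88 mM | 40 h | all but substrate at the start; substrate goes in evenly over 20.0 h, the run ends at 40 h |
| alder | 0.80 M | 0.88 mM |  | a single well-mixed tank run continuously and read at steady state, 40 h in it on average |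
| elm | 0.80 M | 0.88 mM | 40 h | everything together in a closed stirred flask, run for 40 h |

1. the set-up with the highest amount of target at the outlet or at the end, in percent of the substrate put in ("none" if the first two lie within 2 percentage points) (birch / alder / elm / none)
2. amount of target at the outlet or at the end, in percent of the substrate put in, birch
3. amount of target at the outlet or at the end, in percent of the substrate put in, alder
4. amount of target at the outlet or at the end, in percent of the substrate put in, elm

- where a step has two of a species, its rate is k times that concentration squared, and two are used at each turn
- the stated concentrations are those of everything mixed, before any reaction; amounts are the same in each set-up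
- the feed brings no volume worth counting
- run time (birch): 40 h

The pairing step takes no substrate, so in elm and birch alike 1/[free catalyst] climbs linearly. Writing k for its constant and c for the starting [free catalyst], the time integral of [free catalyst] is ln(1 + 2kct)/(2k). At 40 h this catalyst exposure, the time integral of [free catalyst], is 71.5 M·s in molar seconds.

Weighting the two catalysed steps by the equilibrium split gives a mean constant of 0.0268 /M/s, and so a half-life of catalysed loss at the start of 8.16 h. Substrate and other conformer relax with a half-life of 2.02 h, and because that is shorter than the catalysed half-life, they count as one pool split in the ratio of 0.472. That pool is pseudo-first-order in exposure, so elm keeps 14.7% of it. Target takes a selectivity share of 59.6% of what reacts, which gives 50.8%.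

The weak link is that share, since elm starts with no other conformer. Over the relaxation time of 2.92 h the pool lacks it, and carrying this shortfall through the balance adds share × 0.472 × 0.0338 /M/s × 0.88 mM × relaxation time, or 8.8 percentage points. That is counted at the starting catalyst, so it sits on the high side, and the reckoning commits to 59.6% for elm.

Alder's well-mixed tank gives a mean exposure of 64.8 M·s, but its outlet keeps the reciprocal of 1 + constant × exposure, or 36.5% of the pool, which is more than elm's 14.7%. Birch's last drop meets 26.8 M·s, which keeps 48.8% of that drop, also more than elm's 14.7%. The reckoning therefore ranks elm first.

The forecast chose elm, because “all the substrate meets the catalyst while it is freshest”. It gave birch 47.5% (44% to 51%), alder 41.8% (40.5% to 43%) and elm 58% (55% to 61%), which for elm is lower than the reckoning.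

The simulation puts elm first at 58.0%, with birch at 46.7% and alder at 41.8%.

In elm the relaxation half-life of 2.02 h stands below the 27 h half-life of substrate by the catalysed step at 40.0 h, when substrate reads 10.5% and other conformer 4.77%, together 15.3% beside the exposure's 14.7%. A neighbour flask, elm with 2.2 × 10⁻⁴ M of free catalyst, has an exposure of 26.0 M·s, which leaves 49.8% of the pool, and it reads substrate 34.3%, other conformer 15.9% and target 31.9%.

(All constants were chosen freely; the rest is arithmetic.)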